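The dihydropyran of the second pyranotropolone (ring C: O1′, C2′, C3′, C4′, C4a′, C9a′) is disconnected at C4′–C3′ and O1′–C2′, i.e. into a tropolone ortho-quinone methide and the terminal vinyl group of a hexatriene carried by the finished first pyranotropolone (rings A and B). The key step exploits the methylene C4′ on C4a′ next to the oxygen-bearing C9a′ and the dienylic C2′–O1′ bond: one catalysed hetero-Diels–Alder reaction joins the two halves, closes the last ring, sets C2′ and gives the unprotected target. Its precursors are a ring-B-bound (E,E)-triene and a hydroxy(hydroxymethyl)tropolone, both made from one bromotropolone.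

Key step: step 15

Remark: ring A = first tropolone, ring B = first dihydropyran, ring C = second dihydropyran, ring D = second tropolone; tropolones are drawn as one of their two fast-exchanging tautomers.
Remark: the O-methylation of step 5 is taken to give the 2,4-dimethoxy isomer drawn; the ether on the other tropolone oxygen would react alike and converge after the later hydrolyses.
Remark: the bicyclic compounds of steps 2–4 are racemic (one enantiomer drawn); their stereocentres disappear in step 4.

Step 1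
Reactants: 1 2-methylanisole
Product: 2 1-methoxy-2-methylcyclohexa-1,4-diene
Conditions: Li, NH3(l), THF, t-BuOH, −78 °C; then NH4Cl
Reagents that add atoms: none
Why: Birch reduction keeps both donor-bearing carbons sp2, so the ring is protonated at C3 and C6 and the methoxy and methyl groups end on one tetrasubstituted enol ether double bond.

Step 2
Reactants: 2 1-methoxy-2-methylcyclohexa-1,4-diene
Product: 3 7,7-dibromo-1-methoxy-6-methylbicyclo[4.1.0]hept-3-ene (racemic, cis-fused)
Conditions: CHBr3, KOtBu, pentane, −10 °C; used cold and crude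
Reagents that add atoms: bromoform, BrC(Br)Br
Why: Dihalocarbene cyclopropanation, in which the electrophilic carbene should add to the electron-rich tetrasubstituted enol ether and not to the disubstituted double bond; the cis ring fusion is forced.

Step 3
Reactants: 3 7,7-dibromo-1-methoxy-6-methylbicyclo[4.1.0]hept-3-ene
Product: 4 7,7-dibromo-1-methoxy-6-methylbicyclo[4.1.0]heptane-3,4-diol (racemic; cis-diol anti to the CBr2 bridge)
Conditions: OsO4 (2 mol%), NMO, acetone/H2O 10:1, 0 °C
Reagents that add atoms: N-methylmorpholine N-oxide, C[N+]1([O-])CCOCC1; water, O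
Why: Upjohn syn-dihydroxylation of the remaining double bond from the face away from the endo bromine; the configuration of these carbinols is irrelevant because both are oxidised next.

Step 4
Reactants: 4 7,7-dibromo-1-methoxy-6-methylbicyclo[4.1.0]heptane-3,4-diol
Product: 6 5-bromo-2-hydroxy-4-methoxy-6-methylcyclohepta-2,4,6-trien-1-one, via dibromocyclopropane dione 5 (not isolated)
Conditions: DMSO, (CF3CO)2O, CH2Cl2, −60 °C; then Et3N, −60 °C to rt
Reagents that add atoms: none
Why: Swern-type oxidation gives the 1,2-dione, whose bis-enol is a norcaradiene that opens electrocyclically and loses HBr (gem-dibromocyclopropane ring expansion to a tropolone), so the carbene carbon becomes C5–Br between C4–OMe and C6–Me.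

Step 5
Reactants: 6 5-bromo-2-hydroxy-4-methoxy-6-methylcyclohepta-2,4,6-trien-1-one
Product: 7 5-bromo-2,4-dimethoxy-6-methylcyclohepta-2,4,6-trien-1-one
Conditions: MeI, K2CO3, acetone, 50 °C
Reagents that add atoms: iodomethane, CI
Why: Williamson O-alkylation of the tropolonate masks the acidic, metal-chelating hydroxyl group for the two palladium-catalysed couplings.

Step 6
Reactants: 8 methyl (S)-2,2-dimethyl-1,3-dioxolane-4-carboxylate
Product: 10 1-[(4S)-2,2-dimethyl-1,3-dioxolan-4-yl]ethan-1-one, via Weinreb amide 9 (not isolated)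
Conditions: MeNH(OMe)·HCl, i-PrMgCl, THF, −20 °C; then MeMgBr, −20 to 0 °C; NH4Cl (aq)
Reagents that add atoms: N,O-dimethylhydroxylamine hydrochloride, CNOC.Cl (its atoms stay in 9 only); methylmagnesium bromide, C[Mg]Br
Why: One-flask Weinreb ketone synthesis, in which the magnesium chelate of the tetrahedral adduct stops over-addition and the low temperature leaves the α-alkoxy stereocentre untouched.

Step 7
Reactants: 10 1-[(4S)-2,2-dimethyl-1,3-dioxolan-4-yl]ethan-1-one
Product: 11 (4R)-2,2-dimethyl-4-(prop-1-en-2-yl)-1,3-dioxolane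
Conditions: Ph3PCH3Br, KOtBu, THF, 0 °C
Reagents that add atoms: methyltriphenylphosphonium bromide, C[P+](c1ccccc1)(c1ccccc1)c1ccccc1.[Br-]
Why: Wittig methylenation with the non-stabilised ylide at 0 °C should outrun enolisation of the ketone, so the stereocentre (the future C2) keeps its geometry (the descriptor changes to R only through the priority rules).

Step 8
Reactants: 11 (4R)-2,2-dimethyl-4-(prop-1-en-2-yl)-1,3-dioxolane; 7 5-bromo-2,4-dimethoxy-6-methylcyclohepta-2,4,6-trien-1-one
Product: 13 5-[(2R)-2-[(4R)-2,2-dimethyl-1,3-dioxolan-4-yl]propyl]-2,4-dimethoxy-6-methylcyclohepta-2,4,6-trien-1-one, via alkylborane 12 (not isolated)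
Conditions: 9-BBN, THF, 0 °C to rt; then 7, PdCl2(dppf) (5 mol%), K3PO4 (aq), DMF, 60 °C
Reagents that add atoms: 9-borabicyclo[3.3.1]nonane, [H]B1C2CCCC1CCC2 (its boron and carbons stay in 12 only; 13 keeps one hydrogen from it)
Why: 9-BBN should add to the 1,1-disubstituted alkene anti to the dioxolane CH2 with the allylic hydrogen in the alkene plane (Still–Barrish anti selectivity), which sets the future C3 as R relative to the glycerate-derived centre, and the primary alkylborane then undergoes B-alkyl Suzuki–Miyaura coupling.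

Step 9
Reactants: 13 5-[(2R)-2-[(4R)-2,2-dimethyl-1,3-dioxolan-4-yl]propyl]-2,4-dimethoxy-6-methylcyclohepta-2,4,6-trien-1-one
Product: 16 (2R,3R)-8-hydroxy-2-(hydroxymethyl)-3,5-dimethyl-3,4-dihydrocyclohepta[b]pyran-7(2H)-one, via diol 14 (not isolated), via pyranotropone methyl ether 15 (not isolated)
Conditions: 3 M HCl (aq), THF, 65 °C
Reagents that add atoms: water, O
Why: Acetal hydrolysis frees the secondary alcohol, which displaces the C4 methoxy group by 6-exo addition–elimination (vinylogous transesterification; the C–O bond of the stereocentre is not broken, so trans-2R,3R is kept and the seven-ring ether from the primary alcohol reverts), and the tropolone methyl ether is then hydrolysed as a vinylogous ester.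

Step 10
Reactants: 16 (2R,3R)-8-hydroxy-2-(hydroxymethyl)-3,5-dimethyl-3,4-dihydrocyclohepta[b]pyran-7(2H)-one
Product: 17 (2R,3R)-8-hydroxy-3,5-dimethyl-7-oxo-2,3,4,7-tetrahydrocyclohepta[b]pyran-2-carbaldehyde
Conditions: Dess–Martin periodinane, NaHCO3, CH2Cl2, 0 °C
Reagents that add atoms: none
Why: Dess–Martin oxidation of the primary alcohol under buffered conditions; any epimerisation at C2 would return to the favoured 2,3-trans aldehyde, C3 being fixed.

Step 11
Reactants: 17 (2R,3R)-8-hydroxy-3,5-dimethyl-7-oxo-2,3,4,7-tetrahydrocyclohepta[b]pyran-2-carbaldehyde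
Product: 18 (2E)-3-[(2R,3R)-8-hydroxy-3,5-dimethyl-7-oxo-2,3,4,7-tetrahydrocyclohepta[b]pyran-2-yl]prop-2-enal
Conditions: Ph3P=CHCHO, toluene, 50 °C
Reagents that add atoms: (triphenylphosphoranylidene)acetaldehyde, O=CC=P(c1ccccc1)(c1ccccc1)c1ccccc1
Why: Wittig reaction with a stabilised ylide, which should give the E-enal and is not basic enough to disturb the tropolone or C2.

Step 12
Reactants: 18 (2E)-3-[(2R,3R)-8-hydroxy-3,5-dimethyl-7-oxo-2,3,4,7-tetrahydrocyclohepta[b]pyran-2-yl]prop-2-enal
Product: 19 (2R,3R)-2-[(1E,3E)-hexa-1,3,5-trien-1-yl]-8-hydroxy-3,5-dimethyl-3,4-dihydrocyclohepta[b]pyran-7(2H)-one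
Conditions: diethyl allylphosphonate, LiHMDS (2.3 equiv), THF/DMPU, −78 to 0 °C; NH4Cl (aq)
Reagents that add atoms: diethyl allylphosphonate, C=CCP(=O)(OCC)OCC
Why: Horner–Wadsworth–Emmons olefination through α-attack of the allylphosphonate anion should give the new E double bond and the terminal vinyl group; the extra base holds the tropolone as its lithium salt.

Step 13
Reactants: 7 5-bromo-2,4-dimethoxy-6-methylcyclohepta-2,4,6-trien-1-one
Product: 20 5-(hydroxymethyl)-2,4-dimethoxy-6-methylcyclohepta-2,4,6-trien-1-one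
Conditions: Bu3SnCH2OH, Pd(PPh3)4 (5 mol%), 1,4-dioxane, 90 °C
Reagents that add atoms: (tributylstannyl)methanol, CCCC[Sn](CCCC)(CCCC)CO
Why: Stille hydroxymethylation of the bromotropone under neutral conditions installs the future C4′ with its leaving oxygen.

Step 14
Reactants: 20 5-(hydroxymethyl)-2,4-dimethoxy-6-methylcyclohepta-2,4,6-trien-1-one
Product: 22 2,4-dihydroxy-5-(hydroxymethyl)-6-methylcyclohepta-2,4,6-trien-1-one, via tropolone monomethyl ether 21 (not isolated)
Conditions: 2 M NaOH (aq), 1,4-dioxane, 70 °C; then 1 M HCl to pH 4, 0 °C; used at once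
Reagents that add atoms: sodium hydroxide, [Na+].[OH-]
Why: Saponification of the two vinylogous methyl esters by addition–elimination; under base the polyanion cannot lose hydroxide, so the quinone methide precursor should survive until the cold acidification.

Step 15
Reactants: 19 (2R,3R)-2-[(1E,3E)-hexa-1,3,5-trien-1-yl]-8-hydroxy-3,5-dimethyl-3,4-dihydrocyclohepta[b]pyran-7(2H)-one; 22 2,4-dihydroxy-5-(hydroxymethyl)-6-methylcyclohepta-2,4,6-trien-1-one
Product: 24 (2R,3R)-8-hydroxy-2-[(1E,3E)-4-[(2R)-8-hydroxy-5-methyl-7-oxo-2,3,4,7-tetrahydrocyclohepta[b]pyran-2-yl]buta-1,3-dien-1-yl]-3,5-dimethyl-3,4-dihydrocyclohepta[b]pyran-7(2H)-one (CNP0332980.1), via quinone methide 23 (not isolated)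
Conditions: 22 (1.5 equiv, added in portions), (R)-3,3′-bis(2,4,6-triisopropylphenyl)-BINOL N-triflylphosphoramide (10 mol%), 5 Å MS, PhCF3, 35 °C
Reagents that add atoms: none
Why: Proposed new method: the acid dehydrates 22 to the tropolone ortho-quinone methide 23, kept as a hydrogen-bonded contact ion pair at its C9a′ carbonyl oxygen, and the exocyclic methylene (future C4′) is attacked by the terminal CH2 of the triene of 19 in an asynchronous inverse-demand hetero-Diels–Alder reaction that re-forms the aromatic tropolone. The closest known reaction types are the thermal hetero-Diels–Alder reaction of tropolone ortho-quinone methides with alkenes and the chiral phosphoric acid or N-triflylphosphoramide catalysed [4+2] of benzenoid ortho-quinone methides with styrenes (with the related ion-pair allylic etherification of phenols); new is catalyst-controlled induction with a tropolone methide and an unfunctionalised polyene. Ring C is closed by the [4+2] cycloaddition itself, C4′–C3′ and O1′–C2′ being made on one face of the vinyl group (at the stepwise limit a 6-exo collapse of a pentadienyl cation onto the tropolone oxygen inside the chiral ion pair). The only new stereocentre, C2′, is too far from C2 and C3 for substrate control and is set by the catalyst: the C2′–O1′ bond forms at the oxygen that carries the chiral anion, whose 3,3′-aryl walls decide which face of the internal vinyl carbon is offered and force the dienyl chain outwards. The step needs site selectivity for the terminal double bond and oxygen-to-internal-carbon regiochemistry, which the substrate secures because the terminal CH2 is the least hindered, most nucleophilic terminus, attack there puts the developing positive charge on the fully conjugated C2′, the other triene terminus is shielded by ring B and only six-ring closure restores the tropolone.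

Compound list
1 | 2-methylanisole | COc1ccccc1C | starting material
2 | 1-methoxy-2-methylcyclohexa-1,4-diene | COC1=C(C)CC=CC1 | intermediate
3 | 7,7-dibromo-1-methoxy-6-methylbicyclo[4.1.0]hept-3-ene (racemic, cis-fused) | CO[C@]12CC=CC[C@@]1(C)C2(Br)Br | intermediate
4 | 7,7-dibromo-1-methoxy-6-methylbicyclo[4.1.0]heptane-3,4-diol (racemic, cis-diol anti to CBr2) | CO[C@]12C[C@H](O)[C@H](O)C[C@@]1(C)C2(Br)Br | intermediate
5 | 7,7-dibromo-1-methoxy-6-methylbicyclo[4.1.0]heptane-3,4-dione (racemic) | CO[C@]12CC(=O)C(=O)C[C@@]1(C)C2(Br)Br | intermediate (not isolated)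
6 | 5-bromo-2-hydroxy-4-methoxy-6-methylcyclohepta-2,4,6-trien-1-one | COC1=C(Br)C(C)=CC(=O)C(O)=C1 | intermediate
7 | 5-bromo-2,4-dimethoxy-6-methylcyclohepta-2,4,6-trien-1-one | COC1=C(Br)C(C)=CC(=O)C(OC)=C1 | intermediate
8 | methyl (S)-2,2-dimethyl-1,3-dioxolane-4-carboxylate | COC(=O)[C@@H]1COC(C)(C)O1 | starting material
9 | (4S)-N-methoxy-N,2,2-trimethyl-1,3-dioxolane-4-carboxamide | CON(C)C(=O)[C@@H]1COC(C)(C)O1 | intermediate (not isolated)
10 | 1-[(4S)-2,2-dimethyl-1,3-dioxolan-4-yl]ethan-1-one | CC(=O)[C@@H]1COC(C)(C)O1 | intermediate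
11 | (4R)-2,2-dimethyl-4-(prop-1-en-2-yl)-1,3-dioxolane | C=C(C)[C@@H]1COC(C)(C)O1 | intermediate
12 | 9-[(2R)-2-[(4R)-2,2-dimethyl-1,3-dioxolan-4-yl]propyl]-9-borabicyclo[3.3.1]nonane | C[C@H](CB1C2CCCC1CCC2)[C@@H]1COC(C)(C)O1 | intermediate (not isolated)
13 | 5-[(2R)-2-[(4R)-2,2-dimethyl-1,3-dioxolan-4-yl]propyl]-2,4-dimethoxy-6-methylcyclohepta-2,4,6-trien-1-one | COC1=C(C[C@@H](C)[C@@H]2COC(C)(C)O2)C(C)=CC(=O)C(OC)=C1 | intermediate
14 | 5-[(2R,3R)-3,4-dihydroxy-2-methylbutyl]-2,4-dimethoxy-6-methylcyclohepta-2,4,6-trien-1-one | COC1=C(C[C@@H](C)[C@@H](O)CO)C(C)=CC(=O)C(OC)=C1 | intermediate (not isolated)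
15 | (2R,3R)-2-(hydroxymethyl)-8-methoxy-3,5-dimethyl-3,4-dihydrocyclohepta[b]pyran-7(2H)-one | COC1=CC2=C(C[C@@H](C)[C@H](CO)O2)C(C)=CC1=O | intermediate (not isolated)
16 | (2R,3R)-8-hydroxy-2-(hydroxymethyl)-3,5-dimethyl-3,4-dihydrocyclohepta[b]pyran-7(2H)-one | CC1=CC(=O)C(O)=CC2=C1C[C@@H](C)[C@H](CO)O2 | intermediate
17 | (2R,3R)-8-hydroxy-3,5-dimethyl-7-oxo-2,3,4,7-tetrahydrocyclohepta[b]pyran-2-carbaldehyde | CC1=CC(=O)C(O)=CC2=C1C[C@@H](C)[C@H](C=O)O2 | intermediate
18 | (2E)-3-[(2R,3R)-8-hydroxy-3,5-dimethyl-7-oxo-2,3,4,7-tetrahydrocyclohepta[b]pyran-2-yl]prop-2-enal | CC1=CC(=O)C(O)=CC2=C1C[C@@H](C)[C@H](/C=C/C=O)O2 | intermediate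
19 | (2R,3R)-2-[(1E,3E)-hexa-1,3,5-trien-1-yl]-8-hydroxy-3,5-dimethyl-3,4-dihydrocyclohepta[b]pyran-7(2H)-one | CC1=CC(=O)C(O)=CC2=C1C[C@@H](C)[C@H](/C=C/C=C/C=C)O2 | intermediate
20 | 5-(hydroxymethyl)-2,4-dimethoxy-6-methylcyclohepta-2,4,6-trien-1-one | COC1=C(CO)C(C)=CC(=O)C(OC)=C1 | intermediate
21 | 2-hydroxy-5-(hydroxymethyl)-4-methoxy-6-methylcyclohepta-2,4,6-trien-1-one | COC1=C(CO)C(C)=CC(=O)C(O)=C1 | intermediate (not isolated)
22 | 2,4-dihydroxy-5-(hydroxymethyl)-6-methylcyclohepta-2,4,6-trien-1-one | OCC1=C(O)C=C(O)C(=O)C=C1C | intermediate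
23 | 2-hydroxy-6-methyl-5-methylidenecyclohepta-2,6-diene-1,4-dione (tropolone ortho-quinone methide) | C=C1C(C)=CC(=O)C(O)=CC1=O | intermediate (not isolated)
24 | (2R,3R)-8-hydroxy-2-[(1E,3E)-4-[(2R)-8-hydroxy-5-methyl-7-oxo-2,3,4,7-tetrahydrocyclohepta[b]pyran-2-yl]buta-1,3-dien-1-yl]-3,5-dimethyl-3,4-dihydrocyclohepta[b]pyran-7(2H)-one | Cc1cc(=O)c(O)cc2c1C[C@@H](C)[C@H](/C=C/C=C/[C@H]1CCc3c(C)cc(=O)c(O)cc3O1)O2 | target

Total step count: 15. Longest linear sequence: 11 steps (steps 1–5, 8–12, 15).

Steps most likely to fail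

Step 15 (the labelled step). The chiral ion pair may not discriminate the two faces of the terminal vinyl group, an uncatalysed background cycloaddition may compete, and the acid may ionise the dienylic C2–O1 and C2′–O1′ bonds and erode both centres. The fallback uses known chemistry only, sets out from 18 and returns at 24. A second Wittig reaction with Ph3P=CHCHO would extend 18 to the (2E,4E)-dienal F1. Catalytic asymmetric addition of divinylzinc (amino alcohol ligand (+)-MIB, the antipode that gives R-carbinols; one extra equivalent of the zinc reagent for the tropolone) should give the (5R)-vinyl carbinol F2 under ligand control. 9-BBN should hydroborate only its isolated terminal vinyl group to the alkylborane F3, which is coupled in the same flask with 7 (PdCl2(dppf), K3PO4) to the hydroxy dimethoxytropone F4. KOtBu in THF then closes ring C by 6-exo addition–elimination of the alkoxide at the methoxy-bearing tropone carbon; the C–O bond of the stereocentre is not broken, so R is retained, giving the ring D methyl ether F5. LiCl in DMF at 90 °C removes the last O-methyl group to give 24.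

Step 8. The hydroboration may show incomplete anti facial selectivity, and transmetalation to the doubly ortho-substituted bromotropone may be slow, with protodeboronation taking over. The fallback sets out from 11 and returns at 13. Hydroboration with 9-BBN and oxidation (NaOH, H2O2) would give the primary alcohol F6, whose anti diastereomer is purified at this stage. Appel iodination (iodine, PPh3, imidazole) gives the iodide F7, zinc insertion (zinc dust, LiCl, THF) gives the alkylzinc iodide F8, and Negishi coupling with 7 (Pd(OAc)2, SPhos) gives 13.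

Step 12. The ambident allylphosphonate anion may attack through its γ-carbon, the E geometry may erode, and the base may epimerise C2 or start polymerisation of the triene. The fallback sets out from 18 and returns at 19. Takai olefination (CrCl2, CHI3, THF) would give the (1E,3E)-dienyl iodide F9, and Stille coupling with tributyl(vinyl)stannane (Pd(PPh3)4, DMF, rt) gives 19 with the double-bond geometry fixed by the reagents.

Further compounds
F1 | step 15 | (2E,4E)-5-[(2R,3R)-8-hydroxy-3,5-dimethyl-7-oxo-2,3,4,7-tetrahydrocyclohepta[b]pyran-2-yl]penta-2,4-dienal | CC1=CC(=O)C(O)=CC2=C1C[C@@H](C)[C@H](/C=C/C=C/C=O)O2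
F2 | step 15 | (2R,3R)-8-hydroxy-2-[(1E,3E,5R)-5-hydroxyhepta-1,3,6-trien-1-yl]-3,5-dimethyl-3,4-dihydrocyclohepta[b]pyran-7(2H)-one | CC1=CC(=O)C(O)=CC2=C1C[C@@H](C)[C@H](/C=C/C=C/[C@H](O)C=C)O2
F3 | step 15 | (2R,3R)-2-[(1E,3E,5R)-7-(9-borabicyclo[3.3.1]nonan-9-yl)-5-hydroxyhepta-1,3-dien-1-yl]-8-hydroxy-3,5-dimethyl-3,4-dihydrocyclohepta[b]pyran-7(2H)-one | CC1=CC(=O)C(O)=CC2=C1C[C@@H](C)[C@H](/C=C/C=C/[C@H](O)CCB1C3CCCC1CCC3)O2
F4 | step 15 | 5-[(3R,4E,6E)-3-hydroxy-7-[(2R,3R)-8-hydroxy-3,5-dimethyl-7-oxo-2,3,4,7-tetrahydrocyclohepta[b]pyran-2-yl]hepta-4,6-dien-1-yl]-2,4-dimethoxy-6-methylcyclohepta-2,4,6-trien-1-one | CC1=CC(=O)C(O)=CC2=C1C[C@@H](C)[C@H](/C=C/C=C/[C@H](O)CCC1=C(OC)C=C(OC)C(=O)C=C1C)O2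
F5 | step 15 | (2R,3R)-8-hydroxy-2-[(1E,3E)-4-[(2R)-8-methoxy-5-methyl-7-oxo-2,3,4,7-tetrahydrocyclohepta[b]pyran-2-yl]buta-1,3-dien-1-yl]-3,5-dimethyl-3,4-dihydrocyclohepta[b]pyran-7(2H)-one | CC1=CC(=O)C(O)=CC2=C1C[C@@H](C)[C@H](/C=C/C=C/[C@H]1CCC3=C(O1)C=C(OC)C(=O)C=C3C)O2
F6 | step 8 | (2R)-2-[(4R)-2,2-dimethyl-1,3-dioxolan-4-yl]propan-1-ol | C[C@H](CO)[C@@H]1COC(C)(C)O1
F7 | step 8 | (4R)-4-[(2S)-1-iodopropan-2-yl]-2,2-dimethyl-1,3-dioxolane | C[C@H](CI)[C@@H]1COC(C)(C)O1
F8 | step 8 | [(2S)-2-[(4R)-2,2-dimethyl-1,3-dioxolan-4-yl]propyl]zinc iodide | C[C@H](C[Zn]I)[C@@H]1COC(C)(C)O1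
F9 | step 12 | (2R,3R)-8-hydroxy-2-[(1E,3E)-4-iodobuta-1,3-dien-1-yl]-3,5-dimethyl-3,4-dihydrocyclohepta[b]pyran-7(2H)-one | CC1=CC(=O)C(O)=CC2=C1C[C@@H](C)[C@H](/C=C/C=C/I)O2
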